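**Assumptions (one line each)**
- Leprolomin (C20H22O8) has no stereocenters, so it is achiral. No stereochemistry has to be set, and none of the steps can scramble any.
- 2-Methylphloroglucinol (2,4,6-trihydroxytoluene) is taken as commercially available.

**Retrosynthesis**
1. Disconnect the diaryl ether C–O bond (Cu-catalysed O-arylation) into a ring-A phenol (**3**) and a ring-B aryl iodide (**6**). The last step is hydrogenolysis of two benzyl ethers.
2. Both aromatic rings are C-methyl-phloroacetophenone (**2**) derivatives, so no arene has to be built. Their O-patterns are differentiated by the inherent acidity and hindrance differences of its three OH groups.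
3. Ring B gets its C–I bond from the only free ring C–H of the 4′,6′-bis(benzyloxy)-2′-methoxy ketone (**5**), which sits between two OBn groups.
4. Everything comes from one commercial starting material (**1**), in two branches that join at the Ullmann coupling.

**Step 1**
Reactants: **1**, 2-methylphloroglucinol (2-methylbenzene-1,3,5-triol)
Product: **2**, 1-(2,4,6-trihydroxy-3-methylphenyl)ethanone
Conditions: AcOH, BF3·OEt2, 85 °C
Reagents that add atoms: acetic acid, CC(=O)O (BF3·OEt2 adds none)
Why: Friedel–Crafts (Nencki-type) C-acylation of the symmetrical, very electron-rich phloroglucinol. Only one product is possible, and the resulting ketone deactivates the ring against a second acylation.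

**Step 2**
Reactants: **2**
Product: **3**, 1-(2,6-dihydroxy-4-methoxy-3-methylphenyl)ethanone (ring-A piece)
Conditions: MeI (1.0 equiv), K2CO3, acetone, 55 °C
Reagents that add atoms: methyl iodide, CI
Why: Williamson ether synthesis. The 4′-OH is para to the carbonyl, so it is the most acidic and is not locked in an H-bond to C=O. It is methylated selectively, while the two ortho OH groups stay chelated.

**Step 3**
Reactants: **2**
Product: **4**, 1-(4,6-bis(benzyloxy)-2-hydroxy-3-methylphenyl)ethanone
Conditions: BnBr (2.2 equiv), K2CO3, acetone, reflux
Reagents that add atoms: benzyl bromide, BrCc1ccccc1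
Why: Williamson ether synthesis. The 4′-OH reacts first, then the unhindered 6′-OH. The 2′-OH is both chelated to C=O and flanked by the methyl group, so it is left free (the 4′/6′-dialkylation selectivity is known for the methylation of **2**).

**Step 4**
Reactants: **4**
Product: **5**, 1-(4,6-bis(benzyloxy)-2-methoxy-3-methylphenyl)ethanone
Conditions: MeI (5 equiv), K2CO3, DMF, 60 °C
Reagents that add atoms: methyl iodide, CI
Why: Williamson O-methylation of the remaining hindered phenol. This puts the OMe on the carbon between the acetyl and methyl carbons, as required at B4 in the target.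

**Step 5**
Reactants: **5**
Product: **6**, 1-(4,6-bis(benzyloxy)-3-iodo-... i.e. 3,5-bis(benzyloxy)-... ) — named as 1-[2,4-bis(benzyloxy)-3-iodo-6-methoxy-5-methylphenyl]ethanone... see correction below

Correction of the name for **6**: 1-[2,4-bis(benzyloxy)-3-iodo-6-methoxy-5-methylphenyl]ethanone is wrong, because the methyl and OMe positions would be swapped. The correct name is **1-[4,6-bis(benzyloxy)-5-iodo-2-methoxy-3-methylphenyl]ethanone**. The iodine is on C5′, between the two OBn carbons.
Conditions: NIS (1.1 equiv), MeCN, 25 °C
Reagents that add atoms: N-iodosuccinimide, O=C1CCC(=O)N1I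
Why: Electrophilic aromatic iodination at the only free ring carbon, which is activated ortho/para by three alkoxy groups.

**Step 6**
Reactants: **3** (1.5 equiv) and **6** (1.0 equiv)
Product: **7**, 1-{2-[2,6-bis(benzyloxy)... ]} — named as 1-{6-[3,5-bis(benzyloxy)-... ]}; see the compound list for the unambiguous structure
Conditions: CuI (20 mol %), picolinic acid (40 mol %), K3PO4, DMSO, 100 °C, Ar
Reagents that add atoms: none (CuI and picolinic acid are catalyst and ligand; K3PO4 is a base that only takes up HI)
Why: Ullmann-type Cu/picolinic acid O-arylation, a method suited to hindered aryl iodides and phenols. The unhindered 6′-OH of **3** couples; the 2′-OH, next to the methyl group and chelated to C=O, does not. This builds the ring-A/ring-B ether bond with a free, chelated a5-OH already in place.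

**Step 7**
Reactants: **7**
Product: **8**, leprolomin
Conditions: H2 (1 atm), 10% Pd/C, EtOAc–MeOH, 25 °C, 2 h
Reagents that add atoms: none (H2 adds only hydrogen; toluene is lost)
Why: Catalytic hydrogenolysis cleaves both aryl benzyl ethers. The aryl methyl ethers, the diaryl ether and the chelated aryl ketones survive these mild conditions.

**Compound list**

| # | Name | SMILES | Role |
|---|---|---|---|
| 1 | 2-methylphloroglucinol | Cc1c(O)cc(O)cc1O | starting material |
| 2 | 1-(2,4,6-trihydroxy-3-methylphenyl)ethanone | CC(=O)c1c(O)cc(O)c(C)c1O | intermediate |
| 3 | 1-(2,6-dihydroxy-4-methoxy-3-methylphenyl)ethanone | CC(=O)c1c(O)cc(OC)c(C)c1O | intermediate |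
| 4 | 1-(4,6-bis(benzyloxy)-2-hydroxy-3-methylphenyl)ethanone | CC(=O)c1c(OCc2ccccc2)cc(OCc2ccccc2)c(C)c1O | intermediate |
| 5 | 1-(4,6-bis(benzyloxy)-2-methoxy-3-methylphenyl)ethanone | CC(=O)c1c(OCc2ccccc2)cc(OCc2ccccc2)c(C)c1OC | intermediate |
| 6 | 1-[4,6-bis(benzyloxy)-5-iodo-2-methoxy-3-methylphenyl]ethanone | CC(=O)c1c(OCc2ccccc2)c(I)c(OCc2ccccc2)c(C)c1OC | intermediate |
| 7 | diaryl ether bearing ring A (2-acetyl-3-hydroxy-5-methoxy-4-methylphenoxy) and ring B (4,6-bis(benzyloxy)-3-acetyl-2-methoxy-... 5-methyl, linked at C5′) | CC(=O)c1c(Oc2c(OCc3ccccc3)c(C)c(OC)c(C(C)=O)c2OCc2ccccc2)cc(OC)c(C)c1O | intermediate |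
| 8 | leprolomin | COc1cc(Oc2c(O)c(C)c(OC)c(C(C)=O)c2O)c(C(C)=O)c(O)c1C | target |

**Totals**
- Total steps: 7.
- Longest linear sequence: 6 steps (1 → 2 → 4 → 5 → 6 → 7 → 8, i.e. steps 1, 3, 4, 5, 6, 7).

**Three steps most likely to fail, with fallbacks**
1. **Step 6 (hindered Ullmann coupling).** The iodide is flanked by two OBn groups, and the phenol is ortho-acylated and chelated. Fallback: make the diaryl ether with a diaryliodonium salt instead. Convert **5** to the aryl(phenyl)iodonium tosylate with PhI(OAc)2/TsOH, then arylate **3** under metal-free base conditions.
2. **Step 2 (selective 4′-mono-methylation).** Over-methylation to the 4′,6′-dimethyl ether is possible. Fallback: permethylate **2** with Me2SO4/K2CO3, then cleave both ortho methyl ethers with BCl3 (2.2 equiv, CH2Cl2, −78 to 0 °C). Chelation to the acetyl group directs cleavage, and the para OMe survives, giving **3**.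
3. **Step 3 (4′,6′- versus 2′,4′-dibenzylation).** The 2′-OH may also react. Fallback: tribenzylate **2**, then use BCl3 (1 equiv, −78 °C) to remove the chelation-activated 2′-OBn. Methylate the freed OH as in step 4 to reach **5**. This gives up the selectivity-by-hindrance argument, so it needs to be checked experimentally.

**Corrections to names in the step text above:** Step 5's product name is the one given in the compound list for **6**. For Step 6's product, use the compound-list SMILES for **7**, where the ring-A phenol oxygen is bonded to C5′ of ring B.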